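The readings are simulated for substances that don't exist, and the scatter is random.

**What counts.** Amounts are what you compare here: the average chain length (number-average degree of polymerisation) is the monomer in chains divided by the chains begun.

in all of them: protic impurity 0.395 M; pre-initiator 2 mol%
- gamma: free monomer 0.79 M; the very flask that is asked about, followed so far
- delta: free monomer 0.40 M; run made earlier
- flask: free monomer 0.79 M; time 6.0 d

gamma run (percent of the free monomer charged)

| time / h | monomer in chains / % | free monomer / % |
|---|---|---|
| 5.00 | 0 | 91.5 |
| 10.0 | 2.1 | 83.8 |
| 15.0 | 3.8 | 76.4 |
| 20.0 | 6.3 | 69.6 |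
| 25.0 | 9.2 | 63.9 |
| 30.0 | 12.3 | 58.8 |

delta run (percent of the free monomer charged)

| time / d | monomer in chains / % | free monomer / % |
|---|---|---|
| 0.333 | 0.8 | 86.4 |
| 0.500 | 0.5 | 81.5 |
| 0.833 | 2.5 | 70.6 |
| 1.67 | 5.7 | 51.9 |
| 2.50 | 8.3 | 40.8 |
| 4.00 | 9.6 | 29.3 |

(scatter of a reading: 0.5 percentage points)

- average number of monomer units in a chain (chains begun, living or dead) at 6.0 d
- part of the free monomer that has reacted at 6.0 d

- the average divides the monomer in chains by the number of chains begun, living and dead together
- the earlier runs do not show the number of chains; that part of a forecast is a guess

**Testing each number.** Start with the scatter, 0.5 percentage points, and set it against the 12.3% in chains at 30.0 h in the gamma run. Now look at the gap: in that run, at that time, 28.9% of the charge is neither free nor in chains, more than the chains hold, so you must watch that gap. The loading matters directly. If each pre-initiator begins at most one chain, c(chains begun) does not pass the chain ceiling, the loading times the free monomer charged, 0.0158 M. At a given amount of monomer in chains, the length goes inversely with the chain count, so a small relative error in the count passes into the length at like size.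

**The forecast.** It gives a chain length of 28 with 86% of the free monomer reacted, and says: “Chains begun is a guess: at most 0.0158 M, perhaps 0.0125 M”. My own reckoning differs: with half of the forecast's reacted part in chains and chains at the ceiling, I get a length of 21.5.

**The flask.** It gives a chain length of 20.2 with 82.8% of the free monomer reacted.

    pre-initiator → initiator (k = 6.70 × 10⁻⁶ /s)
    protic impurity + free monomer → quenched substrate (k = 1.31 × 10⁻⁵ /M/s)
    free monomer + initiator → living end + monomer in chains (k = 2.57 × 10⁻⁴ /M/s)
    monomer in chains + living end → free monomer + living end, rate k4*[living end] as long as [monomer in chains] is above zero (k = 6.25 × 10⁻⁵ /s)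
    free monomer + living end → monomer in chains + living end, rate k5*[living end]*[free monomer] (k = 4.68 × 10⁻⁴ /M/s)

At 6.00 d this flask holds 38.9% in chains and 0.0152 M of living end, which is 96.2% of the ceiling; the forecast's guess was 0.0125 M. Monomer in chains over the ceiling gives 19.5. The neighbouring flask, charged with 0.099 M of protic impurity, has the same ceiling and holds 67.4% in chains, so the same reckoning gives 33.7; its simulated result is 35.0.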